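Ring C, a phloroglucinol whose C-2 bears the ring-B oxygen, is cut at C-1–C-6 and C-3–C-4. C-2 with C-1 and C-3 is then an aryloxymalonate, and C-4, C-5 and C-6 are the three-carbon chain of dimethyl 3-oxopentanedioate. One double Claisen condensation closes and aromatises ring C, so the crowded B–O–C-2 bond is made earlier by simple O-alkylation. The precursor is the dimethyl malonate carried on O-1 of ring B of a benzyl-protected AB diaryl ether; benzyl ethers are used throughout so that the last step is a hydrogenolysis. Rings D and E are added to O-5 of ring C by SNAr.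

Key step: step 7

Remark: the target has no stereocentre and no hindered axis, so it is achiral and needs no stereocontrol. Locants used below: B-1 bears the oxygen to ring C and B-2 the oxygen from ring A; C-2 bears the ring-B oxygen and C-5 the oxygen to ring D; D-1 is bonded to that oxygen, D-6 bears the oxygen to ring E, D-4 is para to D-1.

Step 1
Reactants: 1 3,5-bis(benzyloxy)phenol
Product: 2 2,4-bis(benzyloxy)-6-hydroxybenzaldehyde
Conditions: MgCl2, Et3N, (CH2O)n, MeCN, reflux; aq. HCl work-up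
Reagents that add atoms: formaldehyde (as paraformaldehyde), C=O
Why: The magnesium-mediated ortho-formylation (Casnati–Skattebøl) delivers formaldehyde only ortho to the chelated phenoxide, and the two ortho positions of 1 are equivalent, so one salicylaldehyde should form.

Step 2
Reactants: 2 2,4-bis(benzyloxy)-6-hydroxybenzaldehyde
Product: 3 2,4-bis(benzyloxy)-6-(methoxymethoxy)benzaldehyde
Conditions: MOMCl, iPr2NEt, CH2Cl2, 0 °C to reflux
Reagents that add atoms: chloromethyl methyl ether, COCCl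
Why: Williamson-type O-alkylation puts an acetal on the future B-1 oxygen that should survive peracid and hot base and later come off with mild acid without loss of benzyl ethers.

Step 3
Reactants: 3 2,4-bis(benzyloxy)-6-(methoxymethoxy)benzaldehyde
Product: 5 2,4-bis(benzyloxy)-6-(methoxymethoxy)phenol, via aryl formate 4 (not isolated)
Conditions: mCPBA, CH2Cl2, 0 °C to rt; NaHCO3 wash; then K2CO3 (cat.), MeOH, rt
Reagents that add atoms: mCPBA, OOC(=O)c1cccc(Cl)c1
Why: Baeyer–Villiger oxidation of the electron-rich 2,4,6-trialkoxybenzaldehyde should proceed with aryl migration, and methanolysis of the formate frees the phenol that becomes the central B-2 oxygen.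

Step 4
Reactants: 5 2,4-bis(benzyloxy)-6-(methoxymethoxy)phenol; 6 1,3-bis(benzyloxy)-5-bromobenzene
Product: 7 1,5-bis(benzyloxy)-2-[3,5-bis(benzyloxy)phenoxy]-3-(methoxymethoxy)benzene
Conditions: CuI (10 mol%), picolinic acid (20 mol%), K3PO4, DMSO, 90 °C, Ar
Reagents that add atoms: none
Why: The Ullmann diaryl ether coupling with the CuI/picolinic acid system accepts 2,6-disubstituted phenoxides, and with the hindrance on the phenol and an unhindered aryl bromide no substitution at a flanked carbon is required.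

Step 5
Reactants: 7 1,5-bis(benzyloxy)-2-[3,5-bis(benzyloxy)phenoxy]-3-(methoxymethoxy)benzene
Product: 8 3,5-bis(benzyloxy)-2-[3,5-bis(benzyloxy)phenoxy]phenol
Conditions: conc. HCl (cat.), MeOH/THF, 50 °C
Reagents that add atoms: none
Why: Acid-catalysed acetal exchange with methanol removes the MOM group as dimethoxymethane while benzyl and diaryl ethers are stable.

Step 6
Reactants: 8 3,5-bis(benzyloxy)-2-[3,5-bis(benzyloxy)phenoxy]phenol; 9 dimethyl bromomalonate
Product: 10 dimethyl 2-{3,5-bis(benzyloxy)-2-[3,5-bis(benzyloxy)phenoxy]phenoxy}propanedioate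
Conditions: K2CO3, acetone, rt to 50 °C
Reagents that add atoms: none
Why: SN2 O-alkylation (Williamson) of the phenoxide with the doubly activated bromide makes the B-1–O–C-2 bond at an sp3 carbon, before that carbon becomes a flanked ring position.

Step 7
Reactants: 10 dimethyl 2-{3,5-bis(benzyloxy)-2-[3,5-bis(benzyloxy)phenoxy]phenoxy}propanedioate; 11 dimethyl 3-oxopentanedioate
Product: 12 dimethyl 5-{3,5-bis(benzyloxy)-2-[3,5-bis(benzyloxy)phenoxy]phenoxy}-2,4,6-trihydroxybenzene-1,3-dicarboxylate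
Conditions: NaOMe (2.5 equiv), MeOH/toluene, reflux with removal of MeOH, Ar; then 1 M HCl, 0 °C
Reagents that add atoms: none
Why: Methoxide generates the enolate of 11, one of its methylene carbons acylates on an ester carbonyl of 10 with loss of methoxide (crossed Claisen condensation), and the other methylene carbon then adds to the second malonate ester carbonyl and expels methoxide, after which three enolisations deliver the aromatic triol as its sodium salt. The closest known reaction is the classical alkoxide condensation of malonic esters with acetonedicarboxylic esters that gives phloroglucinol dicarboxylates. Ring C is closed as a six-membered carbocycle in a 6-exo-trig Dieckmann-type attack of the enolate carbon on the ester carbonyl, forming C-1–C-6 and C-3–C-4. No stereocentre is formed, since every sp3 carbon of the intermediates ends up in the arene. The step needs C-cyclisation to win over O-cyclisation to a pyranone and over retro-Claisen cleavage, which is secured by the stability of the phloroglucinolate as thermodynamic sink under reversible alkoxide conditions and by removal of methanol; no regiochemical choice exists because both partners are symmetric, and the hydrogen on the malonate carbon lets C-2 aromatise with its aryloxy group in place.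

Step 8
Reactants: 12 dimethyl 5-{3,5-bis(benzyloxy)-2-[3,5-bis(benzyloxy)phenoxy]phenoxy}-2,4,6-trihydroxybenzene-1,3-dicarboxylate
Product: 14 2-{3,5-bis(benzyloxy)-2-[3,5-bis(benzyloxy)phenoxy]phenoxy}benzene-1,3,5-triol, via dicarboxylic acid 13 (not isolated)
Conditions: KOH, degassed MeOH/H2O, reflux, Ar; then 2 M HCl to pH 2, 60 °C
Reagents that add atoms: none
Why: Saponification gives a vinylogous β-keto diacid that should lose two CO2 on gentle warming in acid, as in the classical phloroglucinol synthesis, with air excluded because the polyphenolate is oxidisable.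

Step 9
Reactants: 2 2,4-bis(benzyloxy)-6-hydroxybenzaldehyde
Product: 15 2,4,6-tris(benzyloxy)benzaldehyde
Conditions: BnBr, K2CO3, DMF, 60 °C
Reagents that add atoms: benzyl bromide, BrCc1ccccc1
Why: Williamson benzylation of the remaining hydrogen-bonded phenol needs only warm carbonate in a dipolar solvent.

Step 10
Reactants: 15 2,4,6-tris(benzyloxy)benzaldehyde
Product: 17 2,4,6-tris(benzyloxy)phenol, via aryl formate 16 (not isolated)
Conditions: mCPBA, CH2Cl2, 0 °C to rt; NaHCO3 wash; then K2CO3 (cat.), MeOH, rt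
Reagents that add atoms: mCPBA, OOC(=O)c1cccc(Cl)c1
Why: Baeyer–Villiger oxidation with aryl migration followed by formate methanolysis, as in step 3, gives the ring-E phenol.

Step 11
Reactants: 18 2-(3-bromo-4-fluorophenyl)-1,3-dioxolane
Product: 20 3-bromo-5-(1,3-dioxolan-2-yl)-2-fluorophenol, via aryl pinacolboronate 19 (not isolated)
Conditions: [Ir(OMe)(cod)]2 (1.5 mol%), dtbpy (3 mol%), B2pin2 (0.6 equiv), THF, 80 °C; then 30% H2O2, aq. NaOH, 0 °C; aq. NH4Cl
Reagents that add atoms: hydrogen peroxide, OO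
Why: Iridium-catalysed C–H borylation (Hartwig–Miyaura) is sterically controlled and should go to the C–H next to fluorine, the only one without a large ortho neighbour, and alkaline peroxide then oxidises the C–B bond while acetal and C–Br bond survive.

Step 12
Reactants: 20 3-bromo-5-(1,3-dioxolan-2-yl)-2-fluorophenol
Product: 21 2-[3-(benzyloxy)-5-bromo-4-fluorophenyl]-1,3-dioxolane
Conditions: BnBr, K2CO3, DMF, rt
Reagents that add atoms: benzyl bromide, BrCc1ccccc1
Why: Williamson benzylation of the acidic ortho-fluorophenol protects the future D-2 oxygen under conditions that leave the acetal intact.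

Step 13
Reactants: 21 2-[3-(benzyloxy)-5-bromo-4-fluorophenyl]-1,3-dioxolane; 17 2,4,6-tris(benzyloxy)phenol
Product: 23 3-(benzyloxy)-4-fluoro-5-[2,4,6-tris(benzyloxy)phenoxy]benzaldehyde, via dioxolane acetal 22 (not isolated)
Conditions: CuI (10 mol%), picolinic acid (20 mol%), K3PO4, DMSO, 100 °C, Ar; work-up; then 1 M HCl, THF, rt
Reagents that add atoms: water, O
Why: Ullmann coupling joins the hindered phenoxide to a bromide flanked only by fluorine, the acetal keeps that fluorine unactivated toward SNAr during the coupling, and acetal hydrolysis then restores the formyl group that activates it.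

Step 14
Reactants: 14 2-{3,5-bis(benzyloxy)-2-[3,5-bis(benzyloxy)phenoxy]phenoxy}benzene-1,3,5-triol; 23 3-(benzyloxy)-4-fluoro-5-[2,4,6-tris(benzyloxy)phenoxy]benzaldehyde
Product: 25 3-(benzyloxy)-4-[3,5-bis(benzyloxy)-4-{3,5-bis(benzyloxy)-2-[3,5-bis(benzyloxy)phenoxy]phenoxy}phenoxy]-5-[2,4,6-tris(benzyloxy)phenoxy]benzaldehyde, via pentamer diol 24 (not isolated)
Conditions: 23 (1.0 equiv), Cs2CO3, DMF, 80 °C, Ar; then BnBr, rt to 40 °C
Reagents that add atoms: benzyl bromide, BrCc1ccccc1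
Why: In this SNAr the fluorine of 23 is activated by the para formyl group and flanked by two oxygens, so only the O-5 phenoxide of 14, the one with two ortho hydrogens, should attack at a useful rate, and the two flanked phenols are then benzylated in the same flask (Williamson) so that no free phenol meets the peracid.

Step 15
Reactants: 25 3-(benzyloxy)-4-[3,5-bis(benzyloxy)-4-{3,5-bis(benzyloxy)-2-[3,5-bis(benzyloxy)phenoxy]phenoxy}phenoxy]-5-[2,4,6-tris(benzyloxy)phenoxy]benzaldehyde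
Product: 27 3-(benzyloxy)-4-[3,5-bis(benzyloxy)-4-{3,5-bis(benzyloxy)-2-[3,5-bis(benzyloxy)phenoxy]phenoxy}phenoxy]-5-[2,4,6-tris(benzyloxy)phenoxy]phenol, via aryl formate 26 (not isolated)
Conditions: mCPBA, CH2Cl2, 0 °C to rt; NaHCO3 wash; then K2CO3 (cat.), MeOH/THF, rt
Reagents that add atoms: mCPBA, OOC(=O)c1cccc(Cl)c1
Why: Baeyer–Villiger oxidation of the 3,4,5-trioxygenated benzaldehyde with aryl migration, then formate methanolysis, converts the activating formyl group into the D-4 hydroxyl.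

Step 16
Reactants: 27 3-(benzyloxy)-4-[3,5-bis(benzyloxy)-4-{3,5-bis(benzyloxy)-2-[3,5-bis(benzyloxy)phenoxy]phenoxy}phenoxy]-5-[2,4,6-tris(benzyloxy)phenoxy]phenol
Product: 28 CNP0018313.0, 2-[2-(3,5-dihydroxyphenoxy)-3,5-dihydroxyphenoxy]-5-[2,4-dihydroxy-6-(2,4,6-trihydroxyphenoxy)phenoxy]benzene-1,3-diol
Conditions: H2 (1 atm), 10% Pd/C, THF/MeOH, rt; filtration under Ar
Reagents that add atoms: none
Why: Catalytic hydrogenolysis should cleave all ten benzyl ethers under neutral conditions and leave the four diaryl ethers untouched, with toluene as the only by-product.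

Compound list
1 | 3,5-bis(benzyloxy)phenol | Oc1cc(OCc2ccccc2)cc(OCc2ccccc2)c1 | starting material
2 | 2,4-bis(benzyloxy)-6-hydroxybenzaldehyde | O=Cc1c(O)cc(OCc2ccccc2)cc1OCc1ccccc1 | intermediate
3 | 2,4-bis(benzyloxy)-6-(methoxymethoxy)benzaldehyde | COCOc1cc(OCc2ccccc2)cc(OCc2ccccc2)c1C=O | intermediate
4 | 2,4-bis(benzyloxy)-6-(methoxymethoxy)phenyl formate | COCOc1cc(OCc2ccccc2)cc(OCc2ccccc2)c1OC=O | intermediate
5 | 2,4-bis(benzyloxy)-6-(methoxymethoxy)phenol | COCOc1cc(OCc2ccccc2)cc(OCc2ccccc2)c1O | intermediate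
6 | 1,3-bis(benzyloxy)-5-bromobenzene | Brc1cc(OCc2ccccc2)cc(OCc2ccccc2)c1 | starting material
7 | 1,5-bis(benzyloxy)-2-[3,5-bis(benzyloxy)phenoxy]-3-(methoxymethoxy)benzene | COCOc1cc(OCc2ccccc2)cc(OCc2ccccc2)c1Oc1cc(OCc2ccccc2)cc(OCc2ccccc2)c1 | intermediate
8 | 3,5-bis(benzyloxy)-2-[3,5-bis(benzyloxy)phenoxy]phenol (AB phenol) | Oc1cc(OCc2ccccc2)cc(OCc2ccccc2)c1Oc1cc(OCc2ccccc2)cc(OCc2ccccc2)c1 | intermediate
9 | dimethyl bromomalonate | COC(=O)C(Br)C(=O)OC | starting material
10 | dimethyl 2-{3,5-bis(benzyloxy)-2-[3,5-bis(benzyloxy)phenoxy]phenoxy}propanedioate | COC(=O)C(Oc1cc(OCc2ccccc2)cc(OCc2ccccc2)c1Oc1cc(OCc2ccccc2)cc(OCc2ccccc2)c1)C(=O)OC | intermediate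
11 | dimethyl 3-oxopentanedioate | COC(=O)CC(=O)CC(=O)OC | starting material
12 | dimethyl 5-{3,5-bis(benzyloxy)-2-[3,5-bis(benzyloxy)phenoxy]phenoxy}-2,4,6-trihydroxybenzene-1,3-dicarboxylate | COC(=O)c1c(O)c(C(=O)OC)c(O)c(Oc2cc(OCc3ccccc3)cc(OCc3ccccc3)c2Oc2cc(OCc3ccccc3)cc(OCc3ccccc3)c2)c1O | intermediate
13 | 5-{3,5-bis(benzyloxy)-2-[3,5-bis(benzyloxy)phenoxy]phenoxy}-2,4,6-trihydroxybenzene-1,3-dicarboxylic acid | OC(=O)c1c(O)c(C(=O)O)c(O)c(Oc2cc(OCc3ccccc3)cc(OCc3ccccc3)c2Oc2cc(OCc3ccccc3)cc(OCc3ccccc3)c2)c1O | intermediate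
14 | 2-{3,5-bis(benzyloxy)-2-[3,5-bis(benzyloxy)phenoxy]phenoxy}benzene-1,3,5-triol (ABC triol) | Oc1cc(O)c(Oc2cc(OCc3ccccc3)cc(OCc3ccccc3)c2Oc2cc(OCc3ccccc3)cc(OCc3ccccc3)c2)c(O)c1 | intermediate
15 | 2,4,6-tris(benzyloxy)benzaldehyde | O=Cc1c(OCc2ccccc2)cc(OCc2ccccc2)cc1OCc1ccccc1 | intermediate
16 | 2,4,6-tris(benzyloxy)phenyl formate | O=COc1c(OCc2ccccc2)cc(OCc2ccccc2)cc1OCc1ccccc1 | intermediate
17 | 2,4,6-tris(benzyloxy)phenol | Oc1c(OCc2ccccc2)cc(OCc2ccccc2)cc1OCc1ccccc1 | intermediate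
18 | 2-(3-bromo-4-fluorophenyl)-1,3-dioxolane | Fc1ccc(cc1Br)C1OCCO1 | starting material
19 | 2-[3-bromo-5-(1,3-dioxolan-2-yl)-2-fluorophenyl]-4,4,5,5-tetramethyl-1,3,2-dioxaborolane | CC1(C)OB(OC1(C)C)c1cc(cc(Br)c1F)C1OCCO1 | intermediate
20 | 3-bromo-5-(1,3-dioxolan-2-yl)-2-fluorophenol | Oc1cc(cc(Br)c1F)C1OCCO1 | intermediate
21 | 2-[3-(benzyloxy)-5-bromo-4-fluorophenyl]-1,3-dioxolane | Fc1c(Br)cc(cc1OCc1ccccc1)C1OCCO1 | intermediate
22 | 2-{3-(benzyloxy)-4-fluoro-5-[2,4,6-tris(benzyloxy)phenoxy]phenyl}-1,3-dioxolane | Fc1c(Oc2c(OCc3ccccc3)cc(OCc3ccccc3)cc2OCc2ccccc2)cc(cc1OCc1ccccc1)C1OCCO1 | intermediate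
23 | 3-(benzyloxy)-4-fluoro-5-[2,4,6-tris(benzyloxy)phenoxy]benzaldehyde (DE fluoride) | O=Cc1cc(OCc2ccccc2)c(F)c(Oc2c(OCc3ccccc3)cc(OCc3ccccc3)cc2OCc2ccccc2)c1 | intermediate
24 | 3-(benzyloxy)-4-[4-{3,5-bis(benzyloxy)-2-[3,5-bis(benzyloxy)phenoxy]phenoxy}-3,5-dihydroxyphenoxy]-5-[2,4,6-tris(benzyloxy)phenoxy]benzaldehyde | O=Cc1cc(OCc2ccccc2)c(Oc2cc(O)c(Oc3cc(OCc4ccccc4)cc(OCc4ccccc4)c3Oc3cc(OCc4ccccc4)cc(OCc4ccccc4)c3)c(O)c2)c(Oc2c(OCc3ccccc3)cc(OCc3ccccc3)cc2OCc2ccccc2)c1 | intermediate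
25 | 3-(benzyloxy)-4-[3,5-bis(benzyloxy)-4-{3,5-bis(benzyloxy)-2-[3,5-bis(benzyloxy)phenoxy]phenoxy}phenoxy]-5-[2,4,6-tris(benzyloxy)phenoxy]benzaldehyde | O=Cc1cc(OCc2ccccc2)c(Oc2cc(OCc3ccccc3)c(Oc3cc(OCc4ccccc4)cc(OCc4ccccc4)c3Oc3cc(OCc4ccccc4)cc(OCc4ccccc4)c3)c(OCc3ccccc3)c2)c(Oc2c(OCc3ccccc3)cc(OCc3ccccc3)cc2OCc2ccccc2)c1 | intermediate
26 | 3-(benzyloxy)-4-[3,5-bis(benzyloxy)-4-{3,5-bis(benzyloxy)-2-[3,5-bis(benzyloxy)phenoxy]phenoxy}phenoxy]-5-[2,4,6-tris(benzyloxy)phenoxy]phenyl formate | O=COc1cc(OCc2ccccc2)c(Oc2cc(OCc3ccccc3)c(Oc3cc(OCc4ccccc4)cc(OCc4ccccc4)c3Oc3cc(OCc4ccccc4)cc(OCc4ccccc4)c3)c(OCc3ccccc3)c2)c(Oc2c(OCc3ccccc3)cc(OCc3ccccc3)cc2OCc2ccccc2)c1 | intermediate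
27 | 3-(benzyloxy)-4-[3,5-bis(benzyloxy)-4-{3,5-bis(benzyloxy)-2-[3,5-bis(benzyloxy)phenoxy]phenoxy}phenoxy]-5-[2,4,6-tris(benzyloxy)phenoxy]phenol | Oc1cc(OCc2ccccc2)c(Oc2cc(OCc3ccccc3)c(Oc3cc(OCc4ccccc4)cc(OCc4ccccc4)c3Oc3cc(OCc4ccccc4)cc(OCc4ccccc4)c3)c(OCc3ccccc3)c2)c(Oc2c(OCc3ccccc3)cc(OCc3ccccc3)cc2OCc2ccccc2)c1 | intermediate
28 | CNP0018313.0, 2-[2-(3,5-dihydroxyphenoxy)-3,5-dihydroxyphenoxy]-5-[2,4-dihydroxy-6-(2,4,6-trihydroxyphenoxy)phenoxy]benzene-1,3-diol (achiral) | Oc1cc(O)cc(Oc2c(O)cc(O)cc2Oc2c(O)cc(Oc3c(O)cc(O)cc3Oc3c(O)cc(O)cc3O)cc2O)c1 | target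

Total steps: 16. Longest linear sequence: 11 steps (steps 1–8, then 14–16); the ring-E phenol branches from 2 (steps 9–10) and the DE fluoride is built in steps 11–13.

Steps most likely to fail

Step 7 comes first. Under methoxide the malonate of 10 is largely deprotonated and may acylate too slowly, and after the first acylation O-cyclisation to a pyranone or retro-Claisen loss of a methoxycarbonyl group may outrun closure of the carbocycle. The fallback forms the same two bonds one at a time with an activated acyl donor and soft enolisation. Compound 10 would be half-saponified (1 equiv KOH, MeOH/THF, 0 °C) to methyl hydrogen 2-(AB-aryloxy)malonate F1 (racemic at a carbon that later becomes aromatic). F1 would be activated with carbonyldiimidazole to the acyl imidazolide F2. F2 would C-acylate the magnesium enolate of 11 (MgCl2, Et3N, MeCN) to give the open-chain dimethyl 2-acyl-3-oxopentanedioate F3. A separate Dieckmann closure with NaOMe in MeOH would then give 12, where the route is rejoined.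

Step 14 is second. Site selectivity may be lost, with attack through the flanked O-1/O-3 phenoxides or double arylation, and substitution at the doubly flanked fluoride may be slow enough for these to compete. The fallback separates differentiation from coupling. Compound 14 would be silylated at low temperature with TIPSCl and imidazole at the unhindered O-5 to give the 5-O-triisopropylsilyl diol F4; wrongly silylated material can be recycled by desilylation. The two flanked phenols would be benzylated (BnBr, K2CO3, acetone) to give the silyl bis(benzyl) ether F5. TBAF would free the single phenol 3,5-bis(benzyloxy)-4-(AB-aryloxy)phenol F6. SNAr of this one phenoxide with 23 (Cs2CO3, DMF) can only give 25, where the route is rejoined.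

Step 13 is third. The phenoxide of 17, flanked by two benzyloxy groups, may bind copper poorly, so that the aryl bromide is reduced or left unchanged; step 4 carries the same risk in milder form. The fallback reverses the role of the ring-D partner. Compound 21 would undergo bromine–magnesium exchange with iPrMgCl·LiCl at −20 °C, followed by B(OMe)3 and neutral aqueous work-up, to give [3-(benzyloxy)-5-(1,3-dioxolan-2-yl)-2-fluorophenyl]boronic acid F7. F7 would be coupled with 17 under Chan–Lam–Evans conditions (Cu(OAc)2, pyridine, 4 Å sieves, CH2Cl2, air), which are known to accept 2,6-disubstituted phenols. This gives 22, which is hydrolysed to 23 as in step 13.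

Further compounds
F1 | step 7 | 2-{3,5-bis(benzyloxy)-2-[3,5-bis(benzyloxy)phenoxy]phenoxy}-3-methoxy-3-oxopropanoic acid (racemic, epimerisable) | COC(=O)C(Oc1cc(OCc2ccccc2)cc(OCc2ccccc2)c1Oc1cc(OCc2ccccc2)cc(OCc2ccccc2)c1)C(=O)O
F2 | step 7 | methyl 2-{3,5-bis(benzyloxy)-2-[3,5-bis(benzyloxy)phenoxy]phenoxy}-3-(imidazol-1-yl)-3-oxopropanoate (racemic, epimerisable) | COC(=O)C(Oc1cc(OCc2ccccc2)cc(OCc2ccccc2)c1Oc1cc(OCc2ccccc2)cc(OCc2ccccc2)c1)C(=O)n1ccnc1
F3 | step 7 | dimethyl 2-(2-{3,5-bis(benzyloxy)-2-[3,5-bis(benzyloxy)phenoxy]phenoxy}-3-methoxy-3-oxopropanoyl)-3-oxopentanedioate (mixture of epimerisable isomers and enols) | COC(=O)CC(=O)C(C(=O)OC)C(=O)C(Oc1cc(OCc2ccccc2)cc(OCc2ccccc2)c1Oc1cc(OCc2ccccc2)cc(OCc2ccccc2)c1)C(=O)OC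
F4 | step 14 | 2-{3,5-bis(benzyloxy)-2-[3,5-bis(benzyloxy)phenoxy]phenoxy}-5-[(triisopropylsilyl)oxy]benzene-1,3-diol | CC(C)[Si](C(C)C)(C(C)C)Oc1cc(O)c(Oc2cc(OCc3ccccc3)cc(OCc3ccccc3)c2Oc2cc(OCc3ccccc3)cc(OCc3ccccc3)c2)c(O)c1
F5 | step 14 | [3,5-bis(benzyloxy)-4-{3,5-bis(benzyloxy)-2-[3,5-bis(benzyloxy)phenoxy]phenoxy}phenoxy]triisopropylsilane | CC(C)[Si](C(C)C)(C(C)C)Oc1cc(OCc2ccccc2)c(Oc2cc(OCc3ccccc3)cc(OCc3ccccc3)c2Oc2cc(OCc3ccccc3)cc(OCc3ccccc3)c2)c(OCc2ccccc2)c1
F6 | step 14 | 3,5-bis(benzyloxy)-4-{3,5-bis(benzyloxy)-2-[3,5-bis(benzyloxy)phenoxy]phenoxy}phenol | Oc1cc(OCc2ccccc2)c(Oc2cc(OCc3ccccc3)cc(OCc3ccccc3)c2Oc2cc(OCc3ccccc3)cc(OCc3ccccc3)c2)c(OCc2ccccc2)c1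
F7 | step 13 | [3-(benzyloxy)-5-(1,3-dioxolan-2-yl)-2-fluorophenyl]boronic acid | OB(O)c1cc(cc(OCc2ccccc2)c1F)C1OCCO1
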